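All runs were generated by integration with made-up constants; scatter was added.

Time is what I follow here, at one constant temperature, and I follow one substrate molecule through it, asking for its chance per minute of becoming product.

| flask | substrate | partner | free catalyst | time |
|---|---|---|---|---|
| winter | 120 mM | 300 mM | 9.60 mM |  |
| summer | 60.0 mM | 240 mM | 9.60 mM |  |
| autumn | 120 mM | 900 mM | 9.60 mM |  |
| noon | 60.0 mM | 300 mM | 9.60 mM |  |
| dawn | 18.0 mM | 300 mM | 9.60 mM | 58 min |

| winter run: time / min | winter run: [product] / mM | summer run: time / min | summer run: [product] / mM | autumn run: time / min | autumn run: [product] / mM | noon run: time / min | noon run: [product] / mM |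
|---|---|---|---|---|---|---|---|
| 2.6 | 3.0 | 2.6 | 1.6 | 2.6 | 4.3 | 2.6 | 0 |
| 7.8 | 6.2 | 7.8 | 1.8 | 7.8 | 21.2 | 7.8 | 0.3 |
| 15 | 10.8 | 15 | 2.7 | 15 | 46.9 | 15 | 2.9 |
| 24 | 17.3 | 24 | 7.4 | 24 | 84.7 | 24 | 6.8 |
| 34 | 30.3 | 34 | 9.8 | 34 | 104.8 | 34 | 11.4 |
| 45 | 43.3 | 45 | 12.2 | 45 | 115.4 | 45 | 15.8 |
| 58 | 61.3 | 58 | 17.2 | 58 | 119.6 | 58 | 21.6 |

(standard deviation of a reading: 1 mM)

- Overall: substrate + partner -> product, with free catalyst as catalyst.
- Constant volume, constant temperature.
- "The second partner" is partner.
- An order is taken over about fifteen percent of the charge, up and down.

- the exponent of [partner] in the starting rate at the charge of the winter run (at the point where two percent of the substrate have become product)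
- the exponent of [substrate] in the starting rate at the charge of the winter run (at the point where two percent of the substrate have become product) (one fixed amount of product, the same in the runs compared)
- the summer run starts with 60.0 mM less of substrate and of partner than the winter run, and with no product. Compared where both hold the same amount of substrate, once fifteen percent of what the summer run was charged with has turned into product, is the summer run faster, slower or alike (within a tenth)?
- product in the dawn run at 58 min, as a share of the substrate charged

I read the noon column first, since it has the partner charge of the dawn run. By 24 min the noon run has made 6.8 mM of product, which takes hardly any of its partner, so partner stands in large excess and over that stretch the substrate's loss can be treated as pseudo-first-order. That reading gives 0.00501 min⁻¹, which is my per-molecule chance: the natural logarithm of substrate charged over substrate left, divided by the time. Read on to 58 min, the noon column gives 0.00769 min⁻¹, higher than the early value, so the chance climbs along the noon run and I carry it to another flask over a like stretch of product.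

Applied to the dawn run for 58 min, the early chance gives 25.2% of its substrate, or 4.54 mM of product, less than the noon reading I took it from, so the stretches are roughly alike and I commit to that share.

The winter column to 15 min gives a chance of 0.00629 min⁻¹, between the two noon values although winter holds more substrate, so I take the substrate order as 1. Winter reaches 10.8 mM at 15 min, and the autumn column passes that product near 4.60 min, in a third of the time on 900 mM of partner against 300 mM, which reads as a partner order of 1.08. Late in winter, with 58.7 mM of substrate left, product gains 1.38 mM min⁻¹. The summer run, holding 50.2 mM near 34 min, gains 0.229 mM min⁻¹, so, although these two substrate amounts are not quite equal, I call summer slower.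

The forecast gives 1.4 for partner, 1 for substrate, slower for summer and 22% for dawn: “Dawn: k≈0.0044 min⁻¹ over 58 min gives about 22%.” My partner order and dawn share differ from these.

The flask gives 1.0 for partner, 1.0 for substrate, slower for summer and 25.5% for dawn.

    free catalyst + substrate + partner → product + free catalyst (3.654 M⁻² min⁻¹)
    free catalyst + impurity → spent catalyst
    substrate + partner + product → 2 product (1.236 M⁻² min⁻¹)

The dawn share corresponds to a per-molecule chance of 0.00507 min⁻¹, beside the 0.00501 min⁻¹ carried from noon. That chance stays low because impurity turns 5.71 mM of the 9.60 mM of free catalyst into spent catalyst at once. The same dawn charge without that loss stands at 50.5% at 58 min, a chance of 0.0121 min⁻¹, which is 2.39 times the dawn value, while free catalyst charged over free catalyst left is 2.47.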